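**Retrosynthetic overview**

- Ring numbering: dihydropyran O1, C2 (methyl), C3 (formyl), C4 (acetate arm), C5 (methyl ester), C6. The strategy rests on the O1–C2 bond: it is the β C–O bond of the C3 aldehyde, and O1 is also the enol oxygen of a formylacetate (O1–C6=C5–CO2Me). The ring is therefore the oxa-Michael adduct of the open enol-dialdehyde 16.
- Disconnections: O1–C2 (the only ring, closed last) gives 16. The ester C–O bond leads to hydroxytyrosol 14, and C5–C6 leads to methyl formate 12 (formylation of the dianion of half-ester 11).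
- C4 comes from enantioselective methanolysis of the prochiral anhydride 10. The E-enal arm comes from SeO2 oxidation of a but-2-en-2-yl group, made by Wittig reaction of dimethyl 3-acetylglutarate 4 (from 1 and 2).

Key step: step 12

Assumption: the sense of step 8 is assigned by analogy with quinine-series openings of 3-alkylglutaric anhydrides; if the S half-ester were formed, the quinidine-series catalyst (DHQD)2AQN would be used instead with no other change.

**Route**

Step 1
Reactants: 1 dimethyl 2-acetylbutanedioate (dimethyl acetylsuccinate); 2 methyl bromoacetate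
Product: 3 trimethyl 2-acetylpropane-1,2,3-tricarboxylate
Conditions: NaH (1.1 equiv), THF, 0 °C; then 2 (1.2 equiv), rt to 50 °C
Reagents that add atoms: none
Why: Acetoacetic ester alkylation: the sodium enolate of the β-keto ester is C-alkylated by the reactive α-bromo ester, which puts both acetate arms on the carbon that becomes C4 (the quaternary centre is removed in step 2, so its configuration is of no consequence).

Step 2
Reactants: 3 trimethyl 2-acetylpropane-1,2,3-tricarboxylate
Product: 4 dimethyl 3-acetylpentanedioate
Conditions: LiCl (2 equiv), H2O (2 equiv), DMSO, 140 °C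
Reagents that add atoms: none
Why: Krapcho dealkoxycarbonylation: chloride demethylates the ester that sits β to the ketone and the carboxylate loses CO2 through the ketone enolate, while the two unactivated acetate esters are left alone; the product is achiral.

Step 3
Reactants: 4 dimethyl 3-acetylpentanedioate; 5 ethyltriphenylphosphonium bromide
Product: 6 dimethyl 3-(but-2-en-2-yl)pentanedioate (E/Z mixture)
Conditions: 5 (1.3 equiv), KN(SiMe3)2 (1.25 equiv), THF, 0 °C; then 4, −78 °C to rt
Reagents that add atoms: none
Why: Wittig olefination with a salt-free unstabilised ylide should add to the methyl ketone faster than it enolises it at low temperature; the E/Z ratio does not matter because step 4 sets the geometry anew.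

Step 4
Reactants: 6 dimethyl 3-(but-2-en-2-yl)pentanedioate
Product: 7 dimethyl 3-[(2E)-1-oxobut-2-en-2-yl]pentanedioate
Conditions: SeO2 (1.3 equiv), wet 1,4-dioxane, 85 °C
Reagents that add atoms: selenium dioxide, O=[Se]=O
Why: Riley allylic oxidation: the ene reaction places selenium on the less substituted alkene carbon and takes hydrogen from the methyl group on the more substituted one (methyl reacts before the methine C–H of the glutarate carbon), the [2,3]-shift returns the double bond with the oxygenated carbon trans to the ethylidene methyl from either alkene isomer, and SeO2 takes the allylic alcohol on to the E-enal.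

Step 5
Reactants: 7 dimethyl 3-[(2E)-1-oxobut-2-en-2-yl]pentanedioate
Product: 8 dimethyl 3-[(1E)-1-(1,3-dioxolan-2-yl)prop-1-en-1-yl]pentanedioate
Conditions: Me3SiOCH2CH2OSiMe3 (1.5 equiv), Me3SiOTf (5 mol%), CH2Cl2, −78 to −20 °C; pyridine quench
Reagents that add atoms: 1,2-bis(trimethylsilyloxy)ethane, C[Si](C)(C)OCCO[Si](C)(C)C
Why: Noyori acetalisation under aprotic conditions at low temperature masks the enal as a dioxolane without conjugate addition or E/Z isomerisation, which is needed for the strong base of step 9.

Step 6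
Reactants: 8 dimethyl 3-[(1E)-1-(1,3-dioxolan-2-yl)prop-1-en-1-yl]pentanedioate
Product: 9 3-[(1E)-1-(1,3-dioxolan-2-yl)prop-1-en-1-yl]pentanedioic acid
Conditions: LiOH (2.5 equiv), THF/H2O (3:1), 0 °C to rt; then cold 0.5 M HCl to pH 3, immediate extraction
Reagents that add atoms: lithium hydroxide, [Li+].[OH-]
Why: Saponification of both methyl esters; the acetal and the alkene are inert to hydroxide and the brief cold acidification should spare the dioxolane.

Step 7
Reactants: 9 3-[(1E)-1-(1,3-dioxolan-2-yl)prop-1-en-1-yl]pentanedioic acid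
Product: 10 4-[(1E)-1-(1,3-dioxolan-2-yl)prop-1-en-1-yl]oxane-2,6-dione
Conditions: N,N'-dicyclohexylcarbodiimide (1.05 equiv), CH2Cl2, 0 °C to rt; filtration
Reagents that add atoms: none
Why: Carbodiimide cyclodehydration of a 3-substituted glutaric acid gives the six-membered anhydride under neutral conditions that the acetal tolerates.

Step 8
Reactants: 10 4-[(1E)-1-(1,3-dioxolan-2-yl)prop-1-en-1-yl]oxane-2,6-dione
Product: 11 (3R)-3-[(1E)-1-(1,3-dioxolan-2-yl)prop-1-en-1-yl]-5-methoxy-5-oxopentanoic acid
Conditions: MeOH (10 equiv), hydroquinine anthraquinone-1,4-diyl diether [(DHQ)2AQN, 20 mol%], Et2O, −40 °C; product taken into aqueous NaHCO3, re-acidified cold to pH 4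
Reagents that add atoms: methanol, CO
Why: Cinchona-alkaloid-catalysed desymmetrising alcoholysis of a prochiral 3-substituted glutaric anhydride: the quinuclidine nitrogen acts as general base and delivers methanol to one of the two enantiotopic carbonyl groups, which sets the future C4 as R.

Step 9
Reactants: 11 (3R)-3-[(1E)-1-(1,3-dioxolan-2-yl)prop-1-en-1-yl]-5-methoxy-5-oxopentanoic acid; 12 methyl formate
Product: 13 (3S,4Z)-3-[(1E)-1-(1,3-dioxolan-2-yl)prop-1-en-1-yl]-5-hydroxy-4-(methoxycarbonyl)pent-4-enoic acid
Conditions: LiN(iPr)2 (2.3 equiv), THF, −78 °C; then 12 (5 equiv), −78 to 0 °C; cold 0.5 M HCl to pH 4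
Reagents that add atoms: none
Why: Crossed Claisen condensation (ester formylation) on the carboxylate/ester-enolate dianion: at −78 °C only the ester arm is enolised, so methyl formate acylates that arm alone and the product rests as its enolate and is isolated as the hydrogen-bonded Z-enol; C4 is not acidic and is retained (its descriptor becomes S only because the priorities change).

Step 10
Reactants: 13 (3S,4Z)-3-[(1E)-1-(1,3-dioxolan-2-yl)prop-1-en-1-yl]-5-hydroxy-4-(methoxycarbonyl)pent-4-enoic acid; 14 hydroxytyrosol, 4-(2-hydroxyethyl)benzene-1,2-diol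
Product: 15 2-(3,4-dihydroxyphenyl)ethyl (3S,4Z)-3-[(1E)-1-(1,3-dioxolan-2-yl)prop-1-en-1-yl]-5-hydroxy-4-(methoxycarbonyl)pent-4-enoate
Conditions: PPh3 (1.3 equiv), diisopropyl azodicarboxylate (1.3 equiv), THF, 0 °C (betaine preformed); then 13 and 14 (1.2 equiv), 0 °C to rt, Ar
Reagents that add atoms: none
Why: Mitsunobu esterification: the carboxylic acid is several pKa units more acidic than the enol and the phenols, so its carboxylate is the species that displaces the alkoxyphosphonium of the primary alcohol, and preforming the betaine keeps free azodicarboxylate away from the enol.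

Step 11
Reactants: 15 2-(3,4-dihydroxyphenyl)ethyl (3S,4Z)-3-[(1E)-1-(1,3-dioxolan-2-yl)prop-1-en-1-yl]-5-hydroxy-4-(methoxycarbonyl)pent-4-enoate
Product: 16 5-[2-(3,4-dihydroxyphenyl)ethyl] 1-methyl (2Z,3S)-2-(hydroxymethylidene)-3-[(2E)-1-oxobut-2-en-2-yl]pentanedioate (open enol-dialdehyde)
Conditions: 1 M aq. HCl/THF (1:4), 0 °C to rt, Ar; extraction, no chromatography
Reagents that add atoms: water, O
Why: Acid hydrolysis of an allylic acetal is fast because the oxocarbenium ion is conjugated, and the esters, the enol and the catechol are stable to cold dilute acid; the E-enal is the stable geometry and the product equilibrates with its cyclic hemiacetal, so it is used crude.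

Step 12
Reactants: 16 5-[2-(3,4-dihydroxyphenyl)ethyl] 1-methyl (2Z,3S)-2-(hydroxymethylidene)-3-[(2E)-1-oxobut-2-en-2-yl]pentanedioate
Product: 17 methyl (2S,3S,4S)-4-{2-[2-(3,4-dihydroxyphenyl)ethoxy]-2-oxoethyl}-3-formyl-2-methyl-3,4-dihydro-2H-pyran-5-carboxylate (target)
Conditions: Et3N (0.2 equiv), CH2Cl2, 0 °C to rt, Ar; AcOH quench; SiO2 chromatography
Reagents that add atoms: none
Why: Triethylamine ionises the chelated formylacetate enol, whose oxygen adds to the ethylidene carbon of the 2-ethylidene enal (conjugate addition) to form O1–C2, and the aldehyde enolate so formed is protonated at C3. The closest known reaction type is the intramolecular oxa-Michael addition of a 1,3-dicarbonyl enol to an enal, the closure by which opened secoiridoid aglycones form this dihydropyran. The one ring (O1, C2, C3, C4, C5, C6) closes in the 6-endo-trig mode. C2 and C3 are set under thermodynamic control by the fixed C4 centre, because the addition is reversible and C3 is enolisable: the preferred half-chair should carry the C4 acetate arm pseudoaxial (away from the C5 ester), the C3 formyl group axial and trans to that arm and the C2 methyl group equatorial, which is the (2S,3S,4S) isomer. The step needs 1,4- over 1,2-addition and O- over C-attack; the 1,2-adduct is a hemiacetal that reverts to 16, C5 is fully substituted so C-attack gives nothing stable, and C4 is not acidic enough for a trialkylamine, so its configuration should hold. Any Z-enal present should give the same product, since both geometries pass through the same enolate.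

**Compound list**

1 | dimethyl 2-acetylbutanedioate | COC(=O)CC(C(C)=O)C(=O)OC | starting material
2 | methyl bromoacetate | COC(=O)CBr | starting material
3 | trimethyl 2-acetylpropane-1,2,3-tricarboxylate | CC(=O)C(CC(=O)OC)(CC(=O)OC)C(=O)OC | intermediate
4 | dimethyl 3-acetylpentanedioate | CC(=O)C(CC(=O)OC)CC(=O)OC | intermediate
5 | ethyltriphenylphosphonium bromide | CC[P+](c1ccccc1)(c1ccccc1)c1ccccc1.[Br-] | starting material
6 | dimethyl 3-(but-2-en-2-yl)pentanedioate, E/Z mixture (Z isomer drawn) | C/C=C(/C)C(CC(=O)OC)CC(=O)OC | intermediate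
7 | dimethyl 3-[(2E)-1-oxobut-2-en-2-yl]pentanedioate | C/C=C(/C=O)C(CC(=O)OC)CC(=O)OC | intermediate
8 | dimethyl 3-[(1E)-1-(1,3-dioxolan-2-yl)prop-1-en-1-yl]pentanedioate | C/C=C(/C1OCCO1)C(CC(=O)OC)CC(=O)OC | intermediate
9 | 3-[(1E)-1-(1,3-dioxolan-2-yl)prop-1-en-1-yl]pentanedioic acid | C/C=C(/C1OCCO1)C(CC(=O)O)CC(=O)O | intermediate
10 | 4-[(1E)-1-(1,3-dioxolan-2-yl)prop-1-en-1-yl]oxane-2,6-dione | C/C=C(/C1OCCO1)C1CC(=O)OC(=O)C1 | intermediate
11 | (3R)-3-[(1E)-1-(1,3-dioxolan-2-yl)prop-1-en-1-yl]-5-methoxy-5-oxopentanoic acid | C/C=C(/C1OCCO1)[C@@H](CC(=O)OC)CC(=O)O | intermediate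
12 | methyl formate | COC=O | starting material
13 | (3S,4Z)-3-[(1E)-1-(1,3-dioxolan-2-yl)prop-1-en-1-yl]-5-hydroxy-4-(methoxycarbonyl)pent-4-enoic acid | C/C=C(/C1OCCO1)[C@@H](/C(C(=O)OC)=C/O)CC(=O)O | intermediate
14 | hydroxytyrosol, 4-(2-hydroxyethyl)benzene-1,2-diol | OCCc1ccc(O)c(O)c1 | starting material
15 | 2-(3,4-dihydroxyphenyl)ethyl (3S,4Z)-3-[(1E)-1-(1,3-dioxolan-2-yl)prop-1-en-1-yl]-5-hydroxy-4-(methoxycarbonyl)pent-4-enoate | C/C=C(/C1OCCO1)[C@@H](/C(C(=O)OC)=C/O)CC(=O)OCCc1ccc(O)c(O)c1 | intermediate
16 | 5-[2-(3,4-dihydroxyphenyl)ethyl] 1-methyl (2Z,3S)-2-(hydroxymethylidene)-3-[(2E)-1-oxobut-2-en-2-yl]pentanedioate | C/C=C(/C=O)[C@@H](/C(C(=O)OC)=C/O)CC(=O)OCCc1ccc(O)c(O)c1 | intermediate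
17 | methyl (2S,3S,4S)-4-{2-[2-(3,4-dihydroxyphenyl)ethoxy]-2-oxoethyl}-3-formyl-2-methyl-3,4-dihydro-2H-pyran-5-carboxylate | COC(=O)C1=CO[C@@H](C)[C@@H](C=O)[C@@H]1CC(=O)OCCc1ccc(O)c(O)c1 | target

**Step count and risks**

Total step count: 12. Longest linear sequence: 12 steps (1 to 17).

Steps most likely to fail:

1. Step 4. The ene step may take hydrogen from the C4 methine or from the ethylidene methyl instead of the intended methyl, and the oxidation may stall at the allylic alcohol or run on to the acid. The fallback brings the formyl carbon in at the aldehyde oxidation level; it sets out from 2 and comes back at 7. Commercial methyl 4,4-dimethoxy-3-oxobutanoate (COC(OC)C(=O)CC(=O)OC) is alkylated twice with 2 (NaH, THF), through dimethyl 2-(2,2-dimethoxyacetyl)butanedioate F1, to trimethyl 2-(2,2-dimethoxyacetyl)propane-1,2,3-tricarboxylate F2. Krapcho dealkoxycarbonylation (LiCl, wet DMSO, 140 °C) should give dimethyl 3-(2,2-dimethoxyacetyl)pentanedioate F3. Wittig reaction with the ylide from 5 should give dimethyl 3-[(1Z)-1-(dimethoxymethyl)prop-1-en-1-yl]pentanedioate F4; α-alkoxy ketones are expected to place the new methyl mainly cis to the acetal carbon. Aqueous acid hydrolysis, with acid-catalysed equilibration of the enal to its more stable E geometry, then gives 7.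

2. Step 10. The alkoxyphosphonium may alkylate the enol oxygen or a phenol, or the enol may add to the azodicarboxylate, so that 13 is consumed without ester formation. The fallback masks the catechol and uses acyl transfer instead; it sets out from 13 and 14 and comes back at 15. Hydroxytyrosol 14 is silylated (tert-butyldimethylsilyl chloride, imidazole, DMF) to the tris(tert-butyldimethylsilyl) ether F5. The primary silyl ether is removed selectively (pyridinium p-toluenesulfonate, EtOH) to give 2-[3,4-bis(tert-butyldimethylsilyloxy)phenyl]ethanol F6. Carbodiimide coupling with 13 (1-ethyl-3-[3-(dimethylamino)propyl]carbodiimide hydrochloride, 4-(dimethylamino)pyridine, CH2Cl2) should give the bis-silyl ester F7; any enol lactone or enol ester formed first is itself an acyl donor that the pyridine catalyst passes on to the alcohol. Phenol desilylation (KHF2, MeOH, rt) gives 15.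

3. Step 12. The thermodynamic preference may be incomplete, leaving C2/C3 epimers and hemiacetal tautomers that are hard to separate from the polar catechol ester. The fallback closes the ring before the catechol fragment is attached; it sets out from 13 and comes back at 17. The acetal of 13 is hydrolysed (1 M aq. HCl/THF) to the open enol-dialdehyde acid F8. Closure under the amine conditions of step 12 should give (2S,3S,4S)-elenolic acid F9, which can be purified as a crystalline amine salt while the mother liquors are re-equilibrated. Mitsunobu esterification of F9 with 14 (PPh3, diisopropyl azodicarboxylate, THF) then gives 17.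

**Further compounds**

F1 | step 4 | dimethyl 2-(2,2-dimethoxyacetyl)butanedioate | COC(OC)C(=O)C(CC(=O)OC)C(=O)OC
F2 | step 4 | trimethyl 2-(2,2-dimethoxyacetyl)propane-1,2,3-tricarboxylate | COC(OC)C(=O)C(CC(=O)OC)(CC(=O)OC)C(=O)OC
F3 | step 4 | dimethyl 3-(2,2-dimethoxyacetyl)pentanedioate | COC(OC)C(=O)C(CC(=O)OC)CC(=O)OC
F4 | step 4 | dimethyl 3-[(1Z)-1-(dimethoxymethyl)prop-1-en-1-yl]pentanedioate | C/C=C(\C(OC)OC)C(CC(=O)OC)CC(=O)OC
F5 | step 10 | tert-butyl{2-[3,4-bis(tert-butyldimethylsilyloxy)phenyl]ethoxy}dimethylsilane | CC(C)(C)[Si](C)(C)OCCc1ccc(O[Si](C)(C)C(C)(C)C)c(O[Si](C)(C)C(C)(C)C)c1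
F6 | step 10 | 2-[3,4-bis(tert-butyldimethylsilyloxy)phenyl]ethanol | OCCc1ccc(O[Si](C)(C)C(C)(C)C)c(O[Si](C)(C)C(C)(C)C)c1
F7 | step 10 | 2-[3,4-bis(tert-butyldimethylsilyloxy)phenyl]ethyl (3S,4Z)-3-[(1E)-1-(1,3-dioxolan-2-yl)prop-1-en-1-yl]-5-hydroxy-4-(methoxycarbonyl)pent-4-enoate | C/C=C(/C1OCCO1)[C@@H](/C(C(=O)OC)=C/O)CC(=O)OCCc1ccc(O[Si](C)(C)C(C)(C)C)c(O[Si](C)(C)C(C)(C)C)c1
F8 | step 12 | (3S,4Z)-5-hydroxy-4-(methoxycarbonyl)-3-[(2E)-1-oxobut-2-en-2-yl]pent-4-enoic acid | C/C=C(/C=O)[C@@H](/C(C(=O)OC)=C/O)CC(=O)O
F9 | step 12 | (2S,3S,4S)-elenolic acid, 2-[(2S,3S,4S)-3-formyl-5-(methoxycarbonyl)-2-methyl-3,4-dihydro-2H-pyran-4-yl]acetic acid | COC(=O)C1=CO[C@@H](C)[C@@H](C=O)[C@@H]1CC(=O)O
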